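**Strategy.** Ring A of the labdane is disconnected at C3–C4, and ring B is drawn from (1R,5R)-verbenone. The key step exploits the strained C4–C7 cyclobutane bond of the pinane ketone, which lies parallel to the C8 carbonyl π system. Lewis acid ionisation releases a C7=C8 titanium enolate and a tertiary C4 cation. The C3 terminus of a (Z)-vinylsilane arm on C10 captures it and closes ring A as a trans-fused C2=C3 cyclohexene; a methoxide quench then sets C9. The precursor is dihydroverbenone carrying at C10 the methyl and a (Z)-3-trimethylsilylallyl group and at C9 the complete (13S) methyl ester side chain, introduced as a chiral-pool iodide.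

Key step: step 9

**Remarks on the chemistry.**
- Labdane numbering is used throughout: verbenone C2, C3, C4, C5, C1, C6, C7 become C8, C9, C10, C5, C7, C4, C6.
- The iodide that delivers the (13S) side chain is methyl (3R)-5-iodo-3-methylpentanoate. Its arrangement in space is that of the (S)-hydroxy ester; the descriptor is R only because iodine outranks the ester branch.
- Assumption: commercial methyl hydrogen (R)-3-methylglutarate is the source of C13.
- The C9 configuration written for 18 is the expected kinetic one and is of no consequence, since C9 is equilibrated in step 9.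
- The silyl group is placed on C3 at the stage of the simple ketone 7, before the ester side chain is present, so that no strong base meets the ester.

Step 1
Reactants: 1 (1R,5R)-(+)-verbenone; 2 allyltrimethylsilane
Product: 4 (1R,4R,5R)-4-allyl-4,6,6-trimethylbicyclo[3.1.1]heptan-2-one, via trichlorotitanium enolate 3 (not isolated)
Conditions: TiCl4, CH2Cl2, −78 °C; then H2O
Reagents that add atoms: allyltrimethylsilane (2), C=CC[Si](C)(C)C
Why: Hosomi–Sakurai conjugate allylation: the TiCl4-complexed enone accepts the allylsilane at the β-carbon (C10) on the face away from the CMe2 bridge, which sets the C10 quaternary centre with the methyl syn to the bridge, and at −78 °C this should be much faster than ionisation of the cyclobutane.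

Step 2
Reactants: 4 (1R,4R,5R)-4-allyl-4,6,6-trimethylbicyclo[3.1.1]heptan-2-one
Product: 6 (1R,4R,5R)-4,6,6-trimethyl-4-(2-oxoethyl)bicyclo[3.1.1]heptan-2-one, via secondary ozonide 5 (not isolated)
Conditions: O3, CH2Cl2, −78 °C; then PPh3, −78 °C to rt
Reagents that add atoms: ozone, [O-][O+]=O
Why: Ozonolysis with reductive work-up cleaves the only alkene to the aldehyde that becomes C2, while the ketone and the cyclobutane are inert and no stereocentre is touched.

Step 3
Reactants: 6 (1R,4R,5R)-4,6,6-trimethyl-4-(2-oxoethyl)bicyclo[3.1.1]heptan-2-one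
Product: 7 (1R,4R,5R)-4,6,6-trimethyl-4-(prop-2-yn-1-yl)bicyclo[3.1.1]heptan-2-one
Conditions: MeC(O)C(N2)P(O)(OMe)2, K2CO3, MeOH, 0 °C to rt
Reagents that add atoms: dimethyl (1-diazo-2-oxopropyl)phosphonate, COP(=O)(OC)C(=[N+]=[N-])C(C)=O
Why: Seyferth–Gilbert homologation in its Ohira–Bestmann form: the diazophosphonate anion released by methoxide condenses with the aldehyde far faster than with the hindered ketone and the alkylidene carbene rearranges to the terminal alkyne that supplies C3, the neighbouring C10 being quaternary and not epimerisable.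

Step 4
Reactants: 7 (1R,4R,5R)-4,6,6-trimethyl-4-(prop-2-yn-1-yl)bicyclo[3.1.1]heptan-2-one
Product: 10 (1R,4R,5R)-4,6,6-trimethyl-4-[3-(trimethylsilyl)prop-2-yn-1-yl]bicyclo[3.1.1]heptan-2-one, via dilithio enolate acetylide 8 (not isolated), via bis(trimethylsilyl) enol ether alkyne 9 (not isolated)
Conditions: LiN(i-Pr)2 (2.2 equiv), THF, −78 °C; Me3SiCl, −78 °C to rt; then 1 M HCl, THF, 0 °C
Reagents that add atoms: chlorotrimethylsilane, C[Si](C)(C)Cl
Why: Double deprotonation (ketone to its C9 enolate, alkyne to its acetylide) followed by silylation puts Me3Si on C3 and on the enolate oxygen, and dilute acid then hydrolyses only the labile silyl enol ether (acetylide C-silylation and enolate O-silylation).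

Step 5
Reactants: 10 (1R,4R,5R)-4,6,6-trimethyl-4-[3-(trimethylsilyl)prop-2-yn-1-yl]bicyclo[3.1.1]heptan-2-one
Product: 11 (1R,4R,5R)-4,6,6-trimethyl-4-[(2Z)-3-(trimethylsilyl)prop-2-en-1-yl]bicyclo[3.1.1]heptan-2-one
Conditions: H2 (1 atm), Pd/CaCO3 poisoned with Pb(OAc)2, quinoline, hexane, rt
Reagents that add atoms: none
Why: Lindlar semihydrogenation: syn delivery of one equivalent of H2 to the silylalkyne on the poisoned palladium surface should give the Z-vinylsilane with the ketone untouched, uptake being stopped after one equivalent.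

Step 6
Reactants: 12 methyl hydrogen (R)-3-methylglutarate
Product: 14 (4S)-4-methyloxan-2-one, via (3S)-5-hydroxy-3-methylpentanoic acid 13 (not isolated)
Conditions: LiBH4, THF, 0 °C to rt; then 2 M HCl, rt
Reagents that add atoms: none
Why: Chemoselective borohydride reduction: the acid is converted at once into its lithium carboxylate, which LiBH4 does not reduce at room temperature, so only the ester becomes CH2OH and acidification closes the δ-lactone; the stereocentre is untouched and, because the two termini exchange roles, (R)-12 maps onto the (13S) side chain.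

Step 7
Reactants: 14 (4S)-4-methyloxan-2-one
Product: 16 methyl (3R)-5-iodo-3-methylpentanoate, via trimethylsilyl (3R)-5-iodo-3-methylpentanoate 15 (not isolated)
Conditions: Me3SiCl, NaI, MeCN, 60 °C; then MeOH, rt
Reagents that add atoms: sodium iodide, [Na+].[I-]; methanol, CO
Why: Silyl iodide opening of a lactone: Me3SiI formed in the flask silylates the carbonyl oxygen and iodide attacks the primary O–CH2 carbon by SN2 without touching the remote stereocentre, and methanol under the HI generated converts the silyl ester into the methyl ester (Fischer esterification).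

Step 8
Reactants: 11 (1R,4R,5R)-4,6,6-trimethyl-4-[(2Z)-3-(trimethylsilyl)prop-2-en-1-yl]bicyclo[3.1.1]heptan-2-one; 16 methyl (3R)-5-iodo-3-methylpentanoate
Product: 18 (1R,3S,4S,5S)-3-[(3S)-5-methoxy-3-methyl-5-oxopentyl]-4,6,6-trimethyl-4-[(2Z)-3-(trimethylsilyl)prop-2-en-1-yl]bicyclo[3.1.1]heptan-2-one, via lithium enolate 17 (not isolated)
Conditions: LiN(i-Pr)2, THF, −78 °C; then 16, DMPU, −78 to 0 °C
Reagents that add atoms: methyl (3R)-5-iodo-3-methylpentanoate (16), ICC[C@H](C)CC(=O)OC
Why: Enolate alkylation: only C9 can be enolised because the C7 bridgehead cannot carry a double bond, and the lithium enolate in the presence of DMPU should displace the primary iodide from the face anti to the CMe2 bridge; C13 arrives intact from 16.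

Step 9
Reactants: 18 (1R,3S,4S,5S)-3-[(3S)-5-methoxy-3-methyl-5-oxopentyl]-4,6,6-trimethyl-4-[(2Z)-3-(trimethylsilyl)prop-2-en-1-yl]bicyclo[3.1.1]heptan-2-one
Product: 22 methyl (13S)-8-oxo-17-norlabd-2-en-15-oate, via ring-opened C4 cation titanium enolate 19 (not isolated), via cyclised trichlorotitanium enolate 20 (not isolated), via C9-epimeric ketone 21 (not isolated)
Conditions: TiCl4 (3 equiv), CH2Cl2, −78 to 0 °C; then NaOMe, MeOH, 0 °C to rt
Reagents that add atoms: none
Why: Proposed new method: TiCl4 bound to the C8 carbonyl should ionise the C4–C7 bond, which is held nearly parallel to the carbonyl π system and carries the cyclobutane strain, to a C7=C8 titanium enolate and a tertiary C4 cation (19); the silicon-bearing C3 of the vinylsilane then bonds to C4, and the C2 cation, stabilised by the β-silicon, loses Me3SiCl to leave the C2=C3 alkene (20). The closest known reaction types are the Lewis acid opening of pinane-type cyclobutyl ketones to 4-substituted cyclohexanone derivatives and vinylsilane-terminated cation cyclisations, which have not been joined in one cascade. Ring A closes in a 6-endo-trig mode with respect to the vinylsilane through a chair in which C4 on C5 and C1 on C10 are both equatorial on ring B, so the preset C5 (from verbenone) and C10 (step 1) centres dictate the trans ring fusion. The only stereocentre adjusted is C9: the methoxide quench epimerises the axial side chain of 21 through the C8 enolate to the equatorial (9R) arrangement of 22 under thermodynamic control. The step needs capture of the C4 cation by C3 to outrun proton loss to an isopropenyl group, chloride capture and direct addition of the weakly nucleophilic vinylsilane to the complexed ketone; the arm is held next to the cation, the Z geometry places silicon axial and aligned with the empty orbital forming at C2, and the tertiary chloride or isopropenyl compound can return to the cation under TiCl4/HCl whereas desilylation is irreversible.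

Step 10
Reactants: 22 methyl (13S)-8-oxo-17-norlabd-2-en-15-oate
Product: 23 methyl (13S)-8-oxo-17-norlabdan-15-oate
Conditions: H2 (1 atm), Pd/C, EtOAc, rt
Reagents that add atoms: none
Why: Heterogeneous catalytic hydrogenation saturates the cis-disubstituted C2=C3 alkene under conditions that leave the ketone and the ester alone, and no stereocentre is formed.

Step 11
Reactants: 23 methyl (13S)-8-oxo-17-norlabdan-15-oate
Product: 24 methyl (13S)-labd-8(17)-en-15-oate
Conditions: Ph3PCH3Br, KOt-Bu, toluene, rt to 80 °C
Reagents that add atoms: methyltriphenylphosphonium bromide, C[P+](c1ccccc1)(c1ccccc1)c1ccccc1.[Br-]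
Why: Wittig methylenation: the non-stabilised ylide adds to the ketone but not to the ester, and the equatorial C9 side chain is already the thermodynamic arrangement, so transient enolisation cannot change it.

Step 12
Reactants: 24 methyl (13S)-labd-8(17)-en-15-oate
Product: 25 methyl (13S)-7α-hydroxylabd-8(17)-en-15-oate
Conditions: SeO2 (cat.), t-BuOOH, CH2Cl2, rt
Reagents that add atoms: tert-butyl hydroperoxide, CC(C)(C)OO (oxygen passed on through selenium dioxide, O=[Se]=O)
Why: SeO2 allylic oxidation (ene reaction then [2,3]-sigmatropic shift) with t-BuOOH as terminal oxidant: the exocyclic alkene reacts at the ring CH2 (C7) in preference to the tertiary C9–H, the axial 7α-hydrogen is removed and oxygen returns on the same axial α face, which sets C7 (R) and restores the C8=C17 alkene.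

Step 13
Reactants: 25 methyl (13S)-7α-hydroxylabd-8(17)-en-15-oate
Product: 26 methyl (13S)-7α-acetoxylabd-8(17)-en-15-oate
Conditions: Ac2O, pyridine, DMAP (cat.), CH2Cl2, rt
Reagents that add atoms: acetic anhydride, CC(=O)OC(C)=O
Why: DMAP-catalysed acylation of the secondary allylic alcohol proceeds with retention at C7 and gives the target.

**Compound list**

1 | (1R,5R)-(+)-verbenone, (1R,5R)-4,6,6-trimethylbicyclo[3.1.1]hept-3-en-2-one | CC1=CC(=O)[C@@H]2C[C@H]1C2(C)C | starting material
2 | allyltrimethylsilane | C=CC[Si](C)(C)C | starting material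
3 | trichlorotitanium enolate of 4 (C8–O–TiCl3, C8=C9) | Cl[Ti](Cl)(Cl)OC=1[C@@H]2C[C@@H](C2(C)C)[C@](C)(CC=C)C=1 | intermediate (not isolated)
4 | (1R,4R,5R)-4-allyl-4,6,6-trimethylbicyclo[3.1.1]heptan-2-one (allyl anti to the CMe2 bridge) | O=C1[C@@H]2C[C@@H](C2(C)C)[C@](C)(CC=C)C1 | intermediate
5 | secondary ozonide of 4 (1,2,4-trioxolan-3-ylmethyl group on C10, trioxolane carbon unassigned) | O=C1[C@@H]2C[C@@H](C2(C)C)[C@](C)(CC3OCOO3)C1 | intermediate (not isolated)
6 | (1R,4R,5R)-4,6,6-trimethyl-4-(2-oxoethyl)bicyclo[3.1.1]heptan-2-one | O=C1[C@@H]2C[C@@H](C2(C)C)[C@](C)(CC=O)C1 | intermediate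
7 | (1R,4R,5R)-4,6,6-trimethyl-4-(prop-2-yn-1-yl)bicyclo[3.1.1]heptan-2-one | O=C1[C@@H]2C[C@@H](C2(C)C)[C@](C)(CC#C)C1 | intermediate
8 | dilithio derivative of 7 (lithium C8=C9 enolate and lithium acetylide) | [Li]OC=1[C@@H]2C[C@@H](C2(C)C)[C@](C)(CC#C[Li])C=1 | intermediate (not isolated)
9 | 4,6,6-trimethyl-2-(trimethylsilyloxy)-4-[3-(trimethylsilyl)prop-2-yn-1-yl]bicyclo[3.1.1]hept-2-ene (trimethylsilyl enol ether of 10, configurations as in 7) | C[Si](C)(C)OC=1[C@@H]2C[C@@H](C2(C)C)[C@](C)(CC#C[Si](C)(C)C)C=1 | intermediate (not isolated)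
10 | (1R,4R,5R)-4,6,6-trimethyl-4-[3-(trimethylsilyl)prop-2-yn-1-yl]bicyclo[3.1.1]heptan-2-one | O=C1[C@@H]2C[C@@H](C2(C)C)[C@](C)(CC#C[Si](C)(C)C)C1 | intermediate
11 | (1R,4R,5R)-4,6,6-trimethyl-4-[(2Z)-3-(trimethylsilyl)prop-2-en-1-yl]bicyclo[3.1.1]heptan-2-one | O=C1[C@@H]2C[C@@H](C2(C)C)[C@](C)(C/C=C\[Si](C)(C)C)C1 | intermediate
12 | methyl hydrogen (R)-3-methylglutarate, (3R)-5-methoxy-3-methyl-5-oxopentanoic acid | COC(=O)C[C@H](C)CC(=O)O | starting material
13 | (3S)-5-hydroxy-3-methylpentanoic acid (lithium salt before acidification) | OCC[C@H](C)CC(=O)O | intermediate (not isolated)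
14 | (4S)-4-methyloxan-2-one | C[C@H]1CCOC(=O)C1 | intermediate
15 | trimethylsilyl (3R)-5-iodo-3-methylpentanoate | ICC[C@H](C)CC(=O)O[Si](C)(C)C | intermediate (not isolated)
16 | methyl (3R)-5-iodo-3-methylpentanoate | ICC[C@H](C)CC(=O)OC | intermediate
17 | lithium C8=C9 enolate of 11 | [Li]OC=1[C@@H]2C[C@@H](C2(C)C)[C@](C)(C/C=C\[Si](C)(C)C)C=1 | intermediate (not isolated)
18 | (1R,3S,4S,5S)-3-[(3S)-5-methoxy-3-methyl-5-oxopentyl]-4,6,6-trimethyl-4-[(2Z)-3-(trimethylsilyl)prop-2-en-1-yl]bicyclo[3.1.1]heptan-2-one (C9 side chain and C10 silylallyl arm both anti to the C4 bridge) | O=C1[C@@H]2C[C@@H](C2(C)C)[C@](C)(C/C=C\[Si](C)(C)C)[C@@H]1CC[C@H](C)CC(=O)OC | intermediate (key-step precursor)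
19 | ring-opened zwitterion: C7=C8 tetrachlorotitanate enolate with the tertiary C4 carbocation on C5 | Cl[Ti-](Cl)(Cl)(Cl)OC1=CC[C@@H]([C+](C)C)[C@](C)(C/C=C\[Si](C)(C)C)[C@@H]1CC[C@H](C)CC(=O)OC | intermediate (not isolated)
20 | C7=C8 trichlorotitanium enolate of 21 (rings A and B closed, C2=C3 alkene) | Cl[Ti](Cl)(Cl)OC1=CC[C@H]2C(C)(C)C=CC[C@]2(C)[C@@H]1CC[C@H](C)CC(=O)OC | intermediate (not isolated)
21 | methyl (5S,9S,10S,13S)-8-oxo-17-norlabd-2-en-15-oate (C9 epimer of 22, side chain axial) | O=C1CC[C@H]2C(C)(C)C=CC[C@]2(C)[C@@H]1CC[C@H](C)CC(=O)OC | intermediate (not isolated)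
22 | methyl (13S)-8-oxo-17-norlabd-2-en-15-oate (5S,9R,10S,13S) | O=C1CC[C@H]2C(C)(C)C=CC[C@]2(C)[C@H]1CC[C@H](C)CC(=O)OC | intermediate (key-step product)
23 | methyl (13S)-8-oxo-17-norlabdan-15-oate (5S,9R,10S,13S) | O=C1CC[C@H]2C(C)(C)CCC[C@]2(C)[C@H]1CC[C@H](C)CC(=O)OC | intermediate
24 | methyl (13S)-labd-8(17)-en-15-oate (5S,9S,10S,13S) | C=C1CC[C@H]2C(C)(C)CCC[C@]2(C)[C@H]1CC[C@H](C)CC(=O)OC | intermediate
25 | methyl (13S)-7α-hydroxylabd-8(17)-en-15-oate (5S,7R,9R,10S,13S) | C=C1[C@H](O)C[C@H]2C(C)(C)CCC[C@]2(C)[C@H]1CC[C@H](C)CC(=O)OC | intermediate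
26 | methyl (13S)-7α-acetoxylabd-8(17)-en-15-oate (5S,7R,9R,10S,13S), CNP0223602.1 | C=C1[C@H](OC(C)=O)C[C@H]2C(C)(C)CCC[C@]2(C)[C@H]1CC[C@H](C)CC(=O)OC | target

**Step count.** Total: 13 steps. Longest linear sequence: 11 steps (steps 1–5 and 8–13, from 1 to 26); the side-chain iodide 16 takes 2 steps (6–7).

**Steps most likely to fail**

Step 9. What may go wrong: capture of the C4 cation by the vinylsilane loses to proton loss, chloride capture, protodesilylation, or direct attack of the vinylsilane on the complexed ketone. The fallback uses known reactions and separates cyclobutane cleavage from ring closure. It sets out from 10. Alkylation with 16 under the conditions of step 8 should give the C9-alkylated silylalkyne ketone F1. The acylative opening known for pinane cyclobutyl ketones (Ac2O, BF3·OEt2, Zn(OAc)2, CH2Cl2, rt) then cleaves C4–C7 at a stage where the alkynylsilane cannot close a six-membered ring, giving the ring-opened enol acetate tertiary acetate F2. Lindlar semihydrogenation as in step 5 gives the Z-vinylsilane F3. Ionisation of the tertiary acetate with SnCl4 in CH2Cl2 at −78 °C starts a conventional vinylsilane-terminated cation cyclisation to the bicyclic enol acetate F4. NaOMe in MeOH cleaves the enol acetate and equilibrates C9, returning to the route at 22.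

Step 8. What may go wrong: slow SN2 displacement at an enolate flanked by the quaternary C10, so that proton transfer, elimination of HI from the iodide, or attack on its ester takes over. In the fallback the C9–C11 bond is made by an aldol reaction instead. It sets out from 16. Kornblum oxidation (DMSO, NaHCO3, 100 °C) gives methyl (3S)-3-methyl-5-oxopentanoate F5. The lithium enolate 17 of ketone 11 adds to it at −78 °C to give the β-hydroxy ketone F6. Mesylation and elimination (MsCl, Et3N; then DBU) give the C9=C11 enone F7. Conjugate reduction with [(Ph3P)CuH]6, which leaves the vinylsilane and the ester alone, gives 18 together with its C9 epimer F8. The fallback returns to the route at 18; F8 needs no separation because both epimers converge on 22 in step 9.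

Step 12. What may go wrong: competing abstraction of the tertiary C9–H, over-oxidation to the C7 enone, and incomplete α-facial selectivity. In the fallback the C7 oxygen is introduced before the methylene group. It sets out from 23. Kinetic enolisation toward C7 (LiN(i-Pr)2, Me3SiCl, THF, −78 °C) gives the Δ7 trimethylsilyl enol ether F9. Rubottom oxidation (mCPBA, NaHCO3, CH2Cl2; then dilute HCl) on the α face, away from the axial C10 methyl, gives the 7α-hydroxy ketone F10. Acetylation as in step 13 gives the 7α-acetoxy ketone F11. Non-basic methylenation (Zn, CH2Br2, TiCl4, THF/CH2Cl2) then returns to the route at the target 26.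

**Further compounds**

F1 | step 9 | (1R,3S,4S,5S)-3-[(3S)-5-methoxy-3-methyl-5-oxopentyl]-4,6,6-trimethyl-4-[3-(trimethylsilyl)prop-2-yn-1-yl]bicyclo[3.1.1]heptan-2-one | O=C1[C@@H]2C[C@@H](C2(C)C)[C@](C)(CC#C[Si](C)(C)C)[C@@H]1CC[C@H](C)CC(=O)OC
F2 | step 9 | ring-opened C7=C8 enol acetate with a 2-acetoxypropan-2-yl group on C5 and the silylpropargyl arm on C10 | CC(=O)OC1=CC[C@@H](C(C)(C)OC(C)=O)[C@](C)(CC#C[Si](C)(C)C)[C@@H]1CC[C@H](C)CC(=O)OC
F3 | step 9 | (Z)-vinylsilane analogue of F2 | CC(=O)OC1=CC[C@@H](C(C)(C)OC(C)=O)[C@](C)(C/C=C\[Si](C)(C)C)[C@@H]1CC[C@H](C)CC(=O)OC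
F4 | step 9 | C7=C8 enol acetate of 21 | CC(=O)OC1=CC[C@H]2C(C)(C)C=CC[C@]2(C)[C@@H]1CC[C@H](C)CC(=O)OC
F5 | step 8 | methyl (3S)-3-methyl-5-oxopentanoate | O=CC[C@H](C)CC(=O)OC
F6 | step 8 | C11-hydroxy aldol adduct of 11 and F5 (C9 and C11 unassigned) | O=C1[C@@H]2C[C@@H](C2(C)C)[C@](C)(C/C=C\[Si](C)(C)C)C1C(O)C[C@H](C)CC(=O)OC
F7 | step 8 | C9=C11 enone from F6 (alkene geometry unassigned) | O=C1[C@@H]2C[C@@H](C2(C)C)[C@](C)(C/C=C\[Si](C)(C)C)C1=CC[C@H](C)CC(=O)OC
F8 | step 8 | C9 epimer of 18 (side chain syn to the C4 bridge) | O=C1[C@@H]2C[C@@H](C2(C)C)[C@](C)(C/C=C\[Si](C)(C)C)[C@H]1CC[C@H](C)CC(=O)OC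
F9 | step 12 | C7=C8 trimethylsilyl enol ether of 23 | C[Si](C)(C)OC1=CC[C@H]2C(C)(C)CCC[C@]2(C)[C@H]1CC[C@H](C)CC(=O)OC
F10 | step 12 | methyl (13S)-7α-hydroxy-8-oxo-17-norlabdan-15-oate | O=C1[C@H](O)C[C@H]2C(C)(C)CCC[C@]2(C)[C@H]1CC[C@H](C)CC(=O)OC
F11 | step 12 | methyl (13S)-7α-acetoxy-8-oxo-17-norlabdan-15-oate | O=C1[C@H](OC(C)=O)C[C@H]2C(C)(C)CCC[C@]2(C)[C@H]1CC[C@H](C)CC(=O)OC
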